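**Retrosynthetic overview**
1. Target 17 (locants: C1 = oxirane carbon bearing CH2OBz, C2 = CHOH, C3 = CHOBz, C4=C5, C6 = oxirane CH, O7 = oxirane oxygen) ⇒ acyclic epoxy diene 16 by ring-closing olefin metathesis at C4=C5; the carbocycle C1–C6 is closed last, on a substrate that already holds the oxirane.
2. Enabling feature: the oxirane ring O7–C1–C6 carries the C2 chain and the C5 vinyl group cis, so the terminal alkene on C3 and the one on C6 sit on one side as a 1,7-diene that can only close to the six-membered ring.
3. 16 ⇒ triene 15 by hydroxyl-directed, A(1,3)-controlled epoxidation (the C2 hydroxyl sets C1 and C6).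
4. 15 ⇒ (Z)-dienal 9 + 3-chloropropenyl benzoate 12 by catalytic asymmetric syn-(benzoyloxy)allylation (forms C2–C3, sets both carbinol centres, delivers free C2-OH next to C3-OBz directly).
5. 9 ⇒ butenolide 4 (from dihydroxyacetone), whose ring fixes the C1=C6 geometry; ring order: temporary butenolide (step 1, opened in step 4), oxirane (step 10), cyclohexene (step 11).

Key step: step 11

Remark 1: 1,3-dihydroxyacetone (1) is used as its commercial dimer, which reacts as the monomer.
Remark 2: the (S,S)-salen chromium catalyst of step 7 is assumed to add to the Si face of 9; if a pilot run shows the opposite sense, the (R,R)-ligand is used with no other change.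

**Step 1**
Reactants: 1 1,3-dihydroxyacetone; 2 ethyl (triphenylphosphoranylidene)acetate
Product: 4 4-(hydroxymethyl)furan-2(5H)-one, via ethyl 4-hydroxy-3-(hydroxymethyl)but-2-enoate 3 (not isolated)
Conditions: CH2Cl2, rt, 16 h
Reagents that add atoms: none
Why: Wittig olefination of the ketone with the stabilized ylide gives enoate 3, in which one of the two equivalent CH2OH groups is necessarily cis to the ester and lactonizes with loss of ethanol, so the later C1=C6 geometry is fixed by a ring; no stereocenter is formed.

**Step 2**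
Reactants: 4 4-(hydroxymethyl)furan-2(5H)-one
Product: 5 4-({[tri(propan-2-yl)silyl]oxy}methyl)furan-2(5H)-one
Conditions: i-Pr3SiCl, imidazole, DMF, 0 °C to rt
Reagents that add atoms: chlorotri(propan-2-yl)silane, CC(C)[Si](Cl)(C(C)C)C(C)C
Why: Standard silylation of the primary alcohol; the bulky triisopropylsilyl group is chosen because it should resist O-to-O silyl migration under the basic conditions of step 4 and survives hydride, ylide and low-valent chromium.

**Step 3**
Reactants: 5 4-({[tri(propan-2-yl)silyl]oxy}methyl)furan-2(5H)-one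
Product: 6 4-({[tri(propan-2-yl)silyl]oxy}methyl)-2,5-dihydrofuran-2-ol (lactol, anomeric mixture)
Conditions: i-Bu2AlH (1.1 equiv), CH2Cl2, −78 °C; aq. KNaC4H4O6 (potassium sodium tartrate) work-up; used crude at once
Reagents that add atoms: none
Why: Partial reduction of a lactone to the lactol through the tetrahedral aluminate that is stable at −78 °C; the hemiacetal centre is inconsequential and the neutral work-up should avoid dehydration to the furan.

**Step 4**
Reactants: 6 4-({[tri(propan-2-yl)silyl]oxy}methyl)-2,5-dihydrofuran-2-ol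
Product: 8 (2E)-2-({[tri(propan-2-yl)silyl]oxy}methyl)penta-2,4-dien-1-ol, via open-chain hydroxy enal 7 (not isolated)
Conditions: Ph3PCH3Br, n-BuLi (3 equiv of ylide), THF, −78 to 0 °C
Reagents that add atoms: methylidenetriphenylphosphorane (made in the flask from methyltriphenylphosphonium bromide and n-BuLi), C=P(c1ccccc1)(c1ccccc1)c1ccccc1
Why: Wittig methylenation of a lactol through its ring-opened hydroxy aldehyde; because the aldehyde and the liberated CH2OH were joined in the ring, the new vinyl group and the free CH2OH arm must be cis on the C1=C6 double bond.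

**Step 5**
Reactants: 8 (2E)-2-({[tri(propan-2-yl)silyl]oxy}methyl)penta-2,4-dien-1-ol
Product: 9 (2Z)-2-({[tri(propan-2-yl)silyl]oxy}methyl)penta-2,4-dienal
Conditions: activated MnO2 (excess), CH2Cl2, 0 °C, dark; filtered and used at once
Reagents that add atoms: none
Why: Chemoselective allylic oxidation with MnO2 under neutral conditions; neutrality, low temperature and immediate use should limit Z-to-E isomerization of the dienal, whose aldehyde stays cis to the vinyl group.

**Step 6**
Reactants: 10 acrolein; 11 benzoyl chloride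
Product: 12 3-chloroprop-1-en-1-yl benzoate (E/Z mixture)
Conditions: ZnCl2 (2 mol %), CH2Cl2, −20 to 0 °C
Reagents that add atoms: none
Why: Lewis-acid-catalysed 1,4-addition of an acyl chloride to acrolein (chloride to C3, acyl to oxygen) is the standard entry to 3-halopropenyl esters; the E/Z mixture is used as such because both isomers should converge on the same allylchromium species.

**Step 7**
Reactants: 9 (2Z)-2-({[tri(propan-2-yl)silyl]oxy}methyl)penta-2,4-dienal; 12 3-chloroprop-1-en-1-yl benzoate
Product: 13 (3R,4R,5Z)-5-({[tri(propan-2-yl)silyl]oxy}methyl)-4-[(trimethylsilyl)oxy]octa-1,5,7-trien-3-yl benzoate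
Conditions: CrCl3 (10 mol %), Mn powder (3 equiv), (S,S)-N,N′-bis(3,5-di-tert-butylsalicylidene)cyclohexane-1,2-diamine (12 mol %), Et3N (20 mol %), Me3SiCl (1.5 equiv), MeCN, rt; pH 7 work-up
Reagents that add atoms: chlorotrimethylsilane, C[Si](C)(C)Cl
Why: Catalytic asymmetric Nozaki–Hiyama–Kishi-type (acyloxy)allylation (Mn as terminal reductant, Me3SiCl for chromium turnover): the γ-benzoyloxyallyl chromium species, held in the Z form by carbonyl-to-chromium chelation, should add through a chair-like six-membered transition state to give the syn C2-O/C3-OBz pair, the chiral salen ligand selects the Si face of the aldehyde to set (3R,4R), and in situ silylation of the chromium alkoxide blocks benzoyl migration.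

**Step 8**
Reactants: 13 (3R,4R,5Z)-5-({[tri(propan-2-yl)silyl]oxy}methyl)-4-[(trimethylsilyl)oxy]octa-1,5,7-trien-3-yl benzoate
Product: 14 (3R,4R,5Z)-4-hydroxy-5-(hydroxymethyl)octa-1,5,7-trien-3-yl benzoate
Conditions: HF·pyridine, pyridine, THF, 0 °C to rt
Reagents that add atoms: none
Why: Buffered fluoride cleavage of both silyl ethers under weakly acidic conditions, which should suppress base-induced benzoyl migration and leaves both stereocenters untouched.

**Step 9**
Reactants: 14 (3R,4R,5Z)-4-hydroxy-5-(hydroxymethyl)octa-1,5,7-trien-3-yl benzoate; 11 benzoyl chloride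
Product: 15 (3R,4R,5Z)-5-[(benzoyloxy)methyl]-4-hydroxyocta-1,5,7-trien-3-yl benzoate
Conditions: BzCl (1.05 equiv), 2,4,6-collidine, CH2Cl2, −78 to −30 °C
Reagents that add atoms: none
Why: Kinetically selective acylation of the primary allylic alcohol over the hindered secondary C2 hydroxyl (flanked by a fully substituted alkene carbon and the benzoyloxy-bearing carbon) with a weak hindered base at low temperature.

**Step 10**
Reactants: 15 (3R,4R,5Z)-5-[(benzoyloxy)methyl]-4-hydroxyocta-1,5,7-trien-3-yl benzoate
Product: 16 {(2R,3S)-2-[(1S,2R)-2-(benzoyloxy)-1-hydroxybut-3-en-1-yl]-3-ethenyloxiran-2-yl}methyl benzoate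
Conditions: mCPBA (1.2 equiv), NaHCO3 (3 equiv), CH2Cl2, 0 °C
Reagents that add atoms: 3-chloroperoxybenzoic acid, OOC(=O)c1cccc(Cl)c1
Why: Hydroxyl-directed (Henbest) peracid epoxidation: allylic 1,3-strain between the cis vinyl group and the C2 substituents places C2-H in the alkene plane, so the hydrogen-bonded peracid should deliver oxygen to the face carrying the hydroxyl (threo product), setting the oxirane carbons as (2R,3S) with the oxygen trans to the C2 hydroxyl in the later ring; the trisubstituted, directed C1=C6 bond reacts ahead of the two monosubstituted alkenes and bicarbonate shields the vinyl oxirane from the acid by-product.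

**Step 11**
Reactants: 16 {(2R,3S)-2-[(1S,2R)-2-(benzoyloxy)-1-hydroxybut-3-en-1-yl]-3-ethenyloxiran-2-yl}methyl benzoate
Product: 17 [(1R,2S,3R,6S)-3-(benzoyloxy)-2-hydroxy-7-oxabicyclo[4.1.0]hept-4-en-1-yl]methyl benzoate
Conditions: RuCl2(=CHPh)(PCy3)(H2IMes) (second-generation Grubbs catalyst, 5 mol %), CH2Cl2 (0.005 M), 40 °C
Reagents that add atoms: none
Why: Ring-closing olefin metathesis by the [2+2]/retro-[2+2] metallacyclobutane mechanism: the ruthenium alkylidene loads onto one terminal vinyl group, forms a ruthenacyclobutane with the other and releases the C4=C5 bond, ethene being lost overall. The closest known reaction type is the ring-closing metathesis of oxygenated octa-1,7-dienes to conduritol-type cyclohexenes, which tolerates free hydroxyls, allylic esters and oxiranes. The six-membered carbocycle is closed by joining the two terminal alkene carbons of the 1,7-diene at C4=C5, the oxirane being an intact spectator that becomes ring-fused. No new stereocenter is formed: the four stereocenters come in from 16 and the new double bond can only be cis in the six-membered ring. The step needs ring closure to win over intermolecular metathesis and needs the oxirane, the free hydroxyl and both benzoates to survive; the cis-oxirane holds the two alkenyl arms on one side within reach, high dilution suppresses oligomerization, and the neutral conditions leave the other groups alone. Because no protecting group remains, this closure should deliver the target directly.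

**Compound list**
1 | 1,3-dihydroxyacetone | O=C(CO)CO | starting material
2 | ethyl (triphenylphosphoranylidene)acetate | CCOC(=O)C=P(c1ccccc1)(c1ccccc1)c1ccccc1 | starting material
3 | ethyl 4-hydroxy-3-(hydroxymethyl)but-2-enoate | CCOC(=O)C=C(CO)CO | intermediate
4 | 4-(hydroxymethyl)furan-2(5H)-one | O=C1OCC(CO)=C1 | intermediate
5 | 4-({[tri(propan-2-yl)silyl]oxy}methyl)furan-2(5H)-one | O=C1OCC(CO[Si](C(C)C)(C(C)C)C(C)C)=C1 | intermediate
6 | 4-({[tri(propan-2-yl)silyl]oxy}methyl)-2,5-dihydrofuran-2-ol (anomeric mixture) | OC1OCC(CO[Si](C(C)C)(C(C)C)C(C)C)=C1 | intermediate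
7 | (2E)-4-hydroxy-3-({[tri(propan-2-yl)silyl]oxy}methyl)but-2-enal (open-chain form of 6, present as its lithium alkoxide) | O=C/C=C(\CO)CO[Si](C(C)C)(C(C)C)C(C)C | intermediate
8 | (2E)-2-({[tri(propan-2-yl)silyl]oxy}methyl)penta-2,4-dien-1-ol | OC/C(CO[Si](C(C)C)(C(C)C)C(C)C)=C\C=C | intermediate
9 | (2Z)-2-({[tri(propan-2-yl)silyl]oxy}methyl)penta-2,4-dienal | O=C/C(CO[Si](C(C)C)(C(C)C)C(C)C)=C\C=C | intermediate
10 | acrolein | C=CC=O | starting material
11 | benzoyl chloride | O=C(Cl)c1ccccc1 | starting material
12 | 3-chloroprop-1-en-1-yl benzoate (E/Z mixture) | ClCC=COC(=O)c1ccccc1 | intermediate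
13 | (3R,4R,5Z)-5-({[tri(propan-2-yl)silyl]oxy}methyl)-4-[(trimethylsilyl)oxy]octa-1,5,7-trien-3-yl benzoate | C=C/C=C(/CO[Si](C(C)C)(C(C)C)C(C)C)[C@@H](O[Si](C)(C)C)[C@H](OC(=O)c1ccccc1)C=C | intermediate
14 | (3R,4R,5Z)-4-hydroxy-5-(hydroxymethyl)octa-1,5,7-trien-3-yl benzoate | C=C/C=C(/CO)[C@@H](O)[C@H](OC(=O)c1ccccc1)C=C | intermediate
15 | (3R,4R,5Z)-5-[(benzoyloxy)methyl]-4-hydroxyocta-1,5,7-trien-3-yl benzoate | C=C/C=C(/COC(=O)c1ccccc1)[C@@H](O)[C@H](OC(=O)c1ccccc1)C=C | intermediate
16 | {(2R,3S)-2-[(1S,2R)-2-(benzoyloxy)-1-hydroxybut-3-en-1-yl]-3-ethenyloxiran-2-yl}methyl benzoate | C=C[C@@H]1O[C@]1(COC(=O)c1ccccc1)[C@@H](O)[C@H](OC(=O)c1ccccc1)C=C | intermediate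
17 | [(1R,2S,3R,6S)-3-(benzoyloxy)-2-hydroxy-7-oxabicyclo[4.1.0]hept-4-en-1-yl]methyl benzoate | O=C(OC[C@]12O[C@H]1C=C[C@@H](OC(=O)c1ccccc1)[C@@H]2O)c1ccccc1 | target

**Totals**
Total step count: 11. Longest linear sequence: 10 steps (steps 1–5 and 7–11); step 6 is a one-step side branch.

**Steps most likely to fail**

Step 7. What may go wrong: insufficient facial and syn/anti control by the chromium catalyst, competing reductive coupling of the dienal by low-valent chromium, benzoyl migration before silylation, or Z-to-E isomerization of the aldehyde. The fallback is a reagent-controlled alkoxyallylboration and sets out from 9. Allyl methoxymethyl ether is lithiated (s-BuLi, THF, −78 °C) and transmetallated with (−)-B-methoxydiisopinocampheylborane and BF3·OEt2. The resulting (Z)-γ-(methoxymethoxy)allylborane should add to the Si face of 9 at −78 °C through a chair transition state (NaOH/H2O2 work-up) to give (3R,4R,5Z)-3-(methoxymethoxy)-5-({[tri(propan-2-yl)silyl]oxy}methyl)octa-1,5,7-trien-4-ol F1. Silylation (TBSOTf, 2,6-lutidine) gives the bis-silyl ether tert-butyl{[(3R,4R,5Z)-3-(methoxymethoxy)-5-({[tri(propan-2-yl)silyl]oxy}methyl)octa-1,5,7-trien-4-yl]oxy}dimethylsilane F2. The methoxymethyl group is removed with ZnBr2/n-PrSH in CH2Cl2 at 0 °C to give (3R,4R,5Z)-4-{[tert-butyl(dimethyl)silyl]oxy}-5-({[tri(propan-2-yl)silyl]oxy}methyl)octa-1,5,7-trien-3-ol F3. Benzoylation (BzCl, pyridine, DMAP) gives (3R,4R,5Z)-4-{[tert-butyl(dimethyl)silyl]oxy}-5-({[tri(propan-2-yl)silyl]oxy}methyl)octa-1,5,7-trien-3-yl benzoate F4. The HF·pyridine conditions of step 8 then remove both silyl groups, and the route is rejoined at 14.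

Step 10. What may go wrong: poor facial selectivity of the directed epoxidation, acid-promoted opening of the vinyl oxirane, or benzoyl migration to the C2 hydroxyl. The fallback moves the epoxidation before the second benzoylation and makes it catalyst-controlled; it sets out from 14. Sharpless asymmetric epoxidation directed by the primary allylic hydroxyl (Ti(OiPr)4, L-(+)-diethyl tartrate, t-BuOOH, 4 Å molecular sieves, CH2Cl2, −20 °C) is used. This tartrate is the one that gives (2S,3S)-3-phenylglycidol from cinnamyl alcohol, and by the same facial rule it should give (1S,2R)-1-[(2R,3S)-3-ethenyl-2-(hydroxymethyl)oxiran-2-yl]-1-hydroxybut-3-en-2-yl benzoate F5. Selective benzoylation of the primary alcohol under the conditions of step 9 then rejoins the route at 16.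

Step 4. What may go wrong: dehydration of the lactol to the furan before olefination, or base-induced silyl migration between the two CH2O arms of the alkoxide, which would scramble the alkene geometry. The fallback uses the furan as a masked cis-enedial, avoids any alkoxide, and sets out from 6. Deliberate dehydration (catalytic pyridinium p-toluenesulfonate, CH2Cl2) gives (furan-3-ylmethoxy)tri(propan-2-yl)silane F6. Oxidative ring opening with singlet oxygen (O2, tetraphenylporphyrin, light, CH2Cl2, −78 °C, then Me2S) gives (2Z)-2-({[tri(propan-2-yl)silyl]oxy}methyl)but-2-enedial F7. One equivalent of Ph3P=CH2 at −78 °C should methylenate the less hindered aldehyde (the one on the CH= carbon), and the route is rejoined at 9, step 5 being skipped.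

**Further compounds**
F1 | step 7 | (3R,4R,5Z)-3-(methoxymethoxy)-5-({[tri(propan-2-yl)silyl]oxy}methyl)octa-1,5,7-trien-4-ol | C=C/C=C(/CO[Si](C(C)C)(C(C)C)C(C)C)[C@@H](O)[C@H](OCOC)C=C
F2 | step 7 | tert-butyl{[(3R,4R,5Z)-3-(methoxymethoxy)-5-({[tri(propan-2-yl)silyl]oxy}methyl)octa-1,5,7-trien-4-yl]oxy}dimethylsilane | C=C/C=C(/CO[Si](C(C)C)(C(C)C)C(C)C)[C@@H](O[Si](C)(C)C(C)(C)C)[C@H](OCOC)C=C
F3 | step 7 | (3R,4R,5Z)-4-{[tert-butyl(dimethyl)silyl]oxy}-5-({[tri(propan-2-yl)silyl]oxy}methyl)octa-1,5,7-trien-3-ol | C=C/C=C(/CO[Si](C(C)C)(C(C)C)C(C)C)[C@@H](O[Si](C)(C)C(C)(C)C)[C@H](O)C=C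
F4 | step 7 | (3R,4R,5Z)-4-{[tert-butyl(dimethyl)silyl]oxy}-5-({[tri(propan-2-yl)silyl]oxy}methyl)octa-1,5,7-trien-3-yl benzoate | C=C/C=C(/CO[Si](C(C)C)(C(C)C)C(C)C)[C@@H](O[Si](C)(C)C(C)(C)C)[C@H](OC(=O)c1ccccc1)C=C
F5 | step 10 | (1S,2R)-1-[(2R,3S)-3-ethenyl-2-(hydroxymethyl)oxiran-2-yl]-1-hydroxybut-3-en-2-yl benzoate | C=C[C@@H]1O[C@]1(CO)[C@@H](O)[C@H](OC(=O)c1ccccc1)C=C
F6 | step 4 | (furan-3-ylmethoxy)tri(propan-2-yl)silane | CC(C)[Si](OCc1ccoc1)(C(C)C)C(C)C
F7 | step 4 | (2Z)-2-({[tri(propan-2-yl)silyl]oxy}methyl)but-2-enedial | O=C/C=C(\C=O)CO[Si](C(C)C)(C(C)C)C(C)C
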